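**Strategy.** Everything hinges on disconnecting the pyrone at O1–C8a, the only carbon–oxygen bond of ring A that sits para to the C6 methoxy group. Ring A can then be built from 2-methoxyresorcinol with three oxygens only. The fourth arrives, and ring C closes, in one anodic dehydrogenative etherification that joins the enol oxygen of a 1,3-diketone to C8a, the single C–H position of ring A. The substrate for this step is a 1-aryl-3-(4-benzyloxyphenyl)propane-1,3-dione whose aryl group carries two benzyloxy groups, the methoxy group and an (R)-N-Boc-pyrrolidin-2-yl unit, set earlier by sparteine-mediated lithiation and Negishi arylation.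

Key step: step 6

Remark: diketone 10 is drawn in its diketo form although it should exist mainly as the chelated enol; the enantiomeric purity set in step 4 is to be checked on 8 and, if needed, raised there by recrystallisation or preparative chiral chromatography.

Step 1
Reactants: 1 2-methoxyresorcinol (2-methoxybenzene-1,3-diol)
Product: 2 1-(2,4-dihydroxy-3-methoxyphenyl)ethan-1-one
Conditions: AcOH, BF3·OEt2, 90 °C; then H2O
Reagents that add atoms: acetic acid, CC(=O)O
Why: Nencki-type Friedel–Crafts C-acylation of the resorcinol should take place ortho to one hydroxyl and para to the other, the two such positions of 1 being equivalent, and the acetyl group introduced deactivates the ring towards a second acylation.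

Step 2
Reactants: 2 1-(2,4-dihydroxy-3-methoxyphenyl)ethan-1-one
Product: 3 1-[2,4-bis(benzyloxy)-3-methoxyphenyl]ethan-1-one
Conditions: BnBr (2.4 equiv), K2CO3, DMF, 70 °C
Reagents that add atoms: benzyl bromide, BrCc1ccccc1
Why: Williamson etherification with excess benzyl bromide and carbonate in warm DMF should alkylate both phenols, including the hydrogen-bonded one next to the ketone.

Step 3
Reactants: 3 1-[2,4-bis(benzyloxy)-3-methoxyphenyl]ethan-1-one
Product: 4 1-[2,4-bis(benzyloxy)-5-bromo-3-methoxyphenyl]ethan-1-one
Conditions: NBS (1.05 equiv), MeCN, 0 °C to rt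
Reagents that add atoms: N-bromosuccinimide, O=C1CCC(=O)N1Br
Why: Electrophilic aromatic bromination should go to C5, which is para to the 2-benzyloxy and ortho to the 4-benzyloxy group, whereas C6 is deactivated by the neighbouring acetyl group and the ketone α-position is not attacked in the absence of acid.

Step 4
Reactants: 5 tert-butyl pyrrolidine-1-carboxylate; 4 1-[2,4-bis(benzyloxy)-5-bromo-3-methoxyphenyl]ethan-1-one
Product: 8 tert-butyl (R)-2-[5-acetyl-2,4-bis(benzyloxy)-3-methoxyphenyl]pyrrolidine-1-carboxylate, via organolithium 6 (not isolated), via organozinc chloride 7 (not isolated)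
Conditions: 5 (1.3 equiv), s-BuLi (1.2 equiv), (−)-sparteine (1.3 equiv), MTBE, −78 °C; ZnCl2 (1.3 equiv, THF), −78 °C to rt; then 4 (1.0 equiv), Pd(OAc)2 (5 mol %), t-Bu3P·HBF4 (6 mol %), rt to 40 °C
Reagents that add atoms: none
Why: Sparteine-mediated enantioselective α-lithiation of the carbamate, transmetalation to zinc and Negishi cross-coupling, the last two with retention, form a known sequence to 2-aryl-N-Boc-pyrrolidines in which (−)-sparteine directs removal of the pro-S hydrogen and thereby sets the (R) configuration of the aryl product, while the methyl ketone of 4 only meets the organozinc species, which neither adds to nor enolises it.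

Step 5
Reactants: 8 tert-butyl (R)-2-[5-acetyl-2,4-bis(benzyloxy)-3-methoxyphenyl]pyrrolidine-1-carboxylate; 9 methyl 4-(benzyloxy)benzoate
Product: 10 tert-butyl (R)-2-{2,4-bis(benzyloxy)-5-[3-(4-(benzyloxy)phenyl)-3-oxopropanoyl]-3-methoxyphenyl}pyrrolidine-1-carboxylate
Conditions: NaH (3 equiv), 9 (1.5 equiv), THF, 65 °C; then AcOH, 0 °C
Reagents that add atoms: none
Why: Crossed Claisen condensation of the methyl ketone enolate with the non-enolisable aryl ester is driven by deprotonation of the 1,3-diketone formed, and the carbamate and the non-acidic benzylic C–H of the pyrrolidine should not be touched by the base.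

Step 6
Reactants: 10 tert-butyl (R)-2-{2,4-bis(benzyloxy)-5-[3-(4-(benzyloxy)phenyl)-3-oxopropanoyl]-3-methoxyphenyl}pyrrolidine-1-carboxylate
Product: 11 tert-butyl (R)-2-[5,7-bis(benzyloxy)-2-(4-(benzyloxy)phenyl)-6-methoxy-4-oxo-4H-chromen-8-yl]pyrrolidine-1-carboxylate
Conditions: undivided cell, graphite anode, Pt cathode, constant current (about 1 mA cm−2, 2.2–2.5 F mol−1), Bu4NPF6 (0.1 M), HFIP/CH2Cl2 (4:1), rt
Reagents that add atoms: none
Why: Proposed new method: one-electron oxidation at the carbon anode in hexafluoroisopropanol should turn ring A, the most electron-rich π-system of 10, into its radical cation; the enol oxygen on C2 then adds to C8a, and loss of a second electron and of the C8a proton restores aromaticity while protons are reduced to H2 at the cathode. The closest known reaction types are anodic dehydrogenative C–O cyclisations onto arenes, such as the lactonisation of biaryl-2-carboxylic acids and benzoxazole formation from anilides, and the FeCl3-mediated oxidative closure of α-aryl ketone enols to benzofurans. Ring C closes in a six-membered mode, 6-endo-trig with respect to the C4a=C8a bond, once the enol leaves its intramolecular chelate, which the strongly hydrogen-bond-donating solvent should favour. No stereocentre is created, and the one at the pyrrolidine C2 is only a spectator. Site selectivity is built in, because C8a is the sole hydrogen-bearing carbon of ring A and the cation formed by attack there is stabilised as an oxocarbenium ion by the para C6 methoxy group, whereas addition at the alkoxy-bearing C5 cannot be completed by proton loss and should revert. Chemoselectivity for ring A over the carbamate α-C–H, the benzyl ethers and ring B is expected from its lower oxidation potential, from the carbamate (which takes the nitrogen lone pair out of play and, through allylic strain, holds the benzylic C–H near the arene plane), and from a low current density with the charge limited to little more than two faradays per mole.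

Step 7
Reactants: 11 tert-butyl (R)-2-[5,7-bis(benzyloxy)-2-(4-(benzyloxy)phenyl)-6-methoxy-4-oxo-4H-chromen-8-yl]pyrrolidine-1-carboxylate
Product: 13 (R)-5,7-bis(benzyloxy)-2-[4-(benzyloxy)phenyl]-6-methoxy-8-(1-methylpyrrolidin-2-yl)-4H-chromen-4-one, via secondary amine 12 (not isolated)
Conditions: TFA/CH2Cl2 (1:4), 0 °C to rt; evaporate; then 37% aq HCHO, NaBH(OAc)3, Et3N, ClCH2CH2Cl, rt
Reagents that add atoms: formaldehyde, C=O
Why: Acidolysis of the tert-butyl carbamate followed by reductive amination of the freed secondary amine with formaldehyde and triacetoxyborohydride are standard operations that leave the chromone and the benzyl ethers alone, and with the 7-oxygen still benzylated no quinone methide can form to erode the benzylic stereocentre.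

Step 8
Reactants: 13 (R)-5,7-bis(benzyloxy)-2-[4-(benzyloxy)phenyl]-6-methoxy-8-(1-methylpyrrolidin-2-yl)-4H-chromen-4-one
Product: 14 (R)-5,7-dihydroxy-2-(4-hydroxyphenyl)-6-methoxy-8-(1-methylpyrrolidin-2-yl)-4H-chromen-4-one
Conditions: H2 (1 atm), 10% Pd/C, THF/MeOH, rt
Reagents that add atoms: none
Why: Catalytic hydrogenolysis over palladium on carbon should cleave the three aryl benzyl ethers at room temperature under neutral conditions, under which the chromone double bond and the ring C–N bond are expected to persist and the freed ortho-hydroxybenzylamine is not driven to retro-Mannich opening.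

**Compound list**

1 | 2-methoxyresorcinol (2-methoxybenzene-1,3-diol) | COc1c(O)cccc1O | starting material
2 | 1-(2,4-dihydroxy-3-methoxyphenyl)ethan-1-one | CC(=O)c1ccc(O)c(OC)c1O | intermediate
3 | 1-[2,4-bis(benzyloxy)-3-methoxyphenyl]ethan-1-one | CC(=O)c1ccc(OCc2ccccc2)c(OC)c1OCc1ccccc1 | intermediate
4 | 1-[2,4-bis(benzyloxy)-5-bromo-3-methoxyphenyl]ethan-1-one | CC(=O)c1cc(Br)c(OCc2ccccc2)c(OC)c1OCc1ccccc1 | intermediate
5 | tert-butyl pyrrolidine-1-carboxylate (N-Boc-pyrrolidine) | CC(C)(C)OC(=O)N1CCCC1 | starting material
6 | (S)-[1-(tert-butoxycarbonyl)pyrrolidin-2-yl]lithium, present as its (−)-sparteine complex (diamine not drawn) | [Li][C@H]1CCCN1C(=O)OC(C)(C)C | intermediate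
7 | (S)-[1-(tert-butoxycarbonyl)pyrrolidin-2-yl]zinc chloride | Cl[Zn][C@H]1CCCN1C(=O)OC(C)(C)C | intermediate
8 | tert-butyl (R)-2-[5-acetyl-2,4-bis(benzyloxy)-3-methoxyphenyl]pyrrolidine-1-carboxylate | CC(=O)c1cc([C@H]2CCCN2C(=O)OC(C)(C)C)c(OCc2ccccc2)c(OC)c1OCc1ccccc1 | intermediate
9 | methyl 4-(benzyloxy)benzoate | COC(=O)c1ccc(OCc2ccccc2)cc1 | starting material
10 | tert-butyl (R)-2-{2,4-bis(benzyloxy)-5-[3-(4-(benzyloxy)phenyl)-3-oxopropanoyl]-3-methoxyphenyl}pyrrolidine-1-carboxylate | COc1c(OCc2ccccc2)c([C@H]2CCCN2C(=O)OC(C)(C)C)cc(C(=O)CC(=O)c2ccc(OCc3ccccc3)cc2)c1OCc1ccccc1 | intermediate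
11 | tert-butyl (R)-2-[5,7-bis(benzyloxy)-2-(4-(benzyloxy)phenyl)-6-methoxy-4-oxo-4H-chromen-8-yl]pyrrolidine-1-carboxylate | COc1c(OCc2ccccc2)c([C@H]2CCCN2C(=O)OC(C)(C)C)c2oc(-c3ccc(OCc4ccccc4)cc3)cc(=O)c2c1OCc1ccccc1 | intermediate
12 | (R)-5,7-bis(benzyloxy)-2-[4-(benzyloxy)phenyl]-6-methoxy-8-(pyrrolidin-2-yl)-4H-chromen-4-one (formed as its trifluoroacetate salt) | COc1c(OCc2ccccc2)c([C@H]2CCCN2)c2oc(-c3ccc(OCc4ccccc4)cc3)cc(=O)c2c1OCc1ccccc1 | intermediate
13 | (R)-5,7-bis(benzyloxy)-2-[4-(benzyloxy)phenyl]-6-methoxy-8-(1-methylpyrrolidin-2-yl)-4H-chromen-4-one | COc1c(OCc2ccccc2)c([C@H]2CCCN2C)c2oc(-c3ccc(OCc4ccccc4)cc3)cc(=O)c2c1OCc1ccccc1 | intermediate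
14 | (R)-5,7-dihydroxy-2-(4-hydroxyphenyl)-6-methoxy-8-(1-methylpyrrolidin-2-yl)-4H-chromen-4-one | COc1c(O)c([C@H]2CCCN2C)c2oc(-c3ccc(O)cc3)cc(=O)c2c1O | target

**Totals.** Total step count: 8. Longest linear sequence: 8 steps (1 to 14); 5 and 9 enter as purchased building blocks.

**Steps most likely to fail**

Step 6 (the new method). Several processes could compete with the intended closure:
- oxidation or proton loss at the carbamate-bearing benzylic carbon, which would erode the stereocentre through an N-acyliminium ion;
- fragmentation of a benzyl ether from the radical cation;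
- capture of the enol oxygen at the alkoxy-bearing C5;
- coupling of enol-derived radicals at C3;
- further oxidation of the flavone formed.

The fallback uses known chemistry, sets out from ketone 8 and makes the same O1–C8a bond from a halide. Bromination of the one remaining ring position with NBS in HFIP at rt should give tert-butyl (R)-2-[3-acetyl-4,6-bis(benzyloxy)-2-bromo-5-methoxyphenyl]pyrrolidine-1-carboxylate F1. Claisen condensation of F1 with 9 (NaH, THF, 65 °C) should give tert-butyl (R)-2-{4,6-bis(benzyloxy)-3-[3-(4-(benzyloxy)phenyl)-3-oxopropanoyl]-2-bromo-5-methoxyphenyl}pyrrolidine-1-carboxylate F2. Copper-catalysed intramolecular Ullmann-type O-arylation of the diketone enolate (CuI, 1,10-phenanthroline, K2CO3, DMF, 100 °C) should then close ring C and return to the route at 11.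

Step 4. The ortho-alkoxy, electron-rich bromide may undergo oxidative addition or transmetalation slowly. The enantiomeric ratio may suffer from incomplete complex-controlled lithiation or from warming the organometallic for long periods. Residual alkyllithium could attack the ketone. The fallback sets out from bromide 4 and gives up catalyst control of configuration in favour of resolution. Decarboxylative arylation of N-Boc-proline (either enantiomer, the α-stereocentre being lost in the radical) with 4 under dual photoredox and nickel catalysis (Ir[dF(CF3)ppy]2(dtbbpy)PF6, NiCl2·glyme, 4,4'-di-tert-butyl-2,2'-bipyridine, Cs2CO3, DMF, blue light, rt) should give racemic tert-butyl 2-[5-acetyl-2,4-bis(benzyloxy)-3-methoxyphenyl]pyrrolidine-1-carboxylate F3. Preparative chromatography of F3 on a chiral stationary phase then supplies the (R) enantiomer, and the route is rejoined at 8.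

Step 8. The tertiary amine may inhibit the palladium surface and leave the debenzylation incomplete. Once the 7-hydroxyl is free, the benzylic C–N bond may be hydrogenolysed. Reversible retro-Mannich opening through an ortho-quinone methide may lower the enantiomeric purity. The fallback replaces reduction by Lewis acid cleavage: from 13, BCl3 with pentamethylbenzene as benzyl cation scavenger (CH2Cl2, −78 °C, then MeOH) should remove the three benzyl groups without hydrogen or metal and without touching the methyl ether. It arrives directly at 14 and makes no new compound (F0).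

Further compounds
F1 | step 6 | tert-butyl (R)-2-[3-acetyl-4,6-bis(benzyloxy)-2-bromo-5-methoxyphenyl]pyrrolidine-1-carboxylate | CC(=O)c1c(Br)c([C@H]2CCCN2C(=O)OC(C)(C)C)c(OCc2ccccc2)c(OC)c1OCc1ccccc1
F2 | step 6 | tert-butyl (R)-2-{4,6-bis(benzyloxy)-3-[3-(4-(benzyloxy)phenyl)-3-oxopropanoyl]-2-bromo-5-methoxyphenyl}pyrrolidine-1-carboxylate | COc1c(OCc2ccccc2)c([C@H]2CCCN2C(=O)OC(C)(C)C)c(Br)c(C(=O)CC(=O)c2ccc(OCc3ccccc3)cc2)c1OCc1ccccc1
F3 | step 4 | racemic tert-butyl 2-[5-acetyl-2,4-bis(benzyloxy)-3-methoxyphenyl]pyrrolidine-1-carboxylate | CC(=O)c1cc(C2CCCN2C(=O)OC(C)(C)C)c(OCc2ccccc2)c(OC)c1OCc1ccccc1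
F0 | step 8 | none | none
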